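## Structural features

The target is made of two units joined by an unfunctionalised CH2–CH2 chain: a cis-fused 1,4,4a,7,8,8a-hexahydronaphthalene, numbered with C1 as the gem-dimethyl carbon (ring B: C1–C4, C4a, C8a; ring A: C4a, C5–C8, C8a), and a 1,2-dioxane (O1, O2, C3–C6) whose C6 carries a methyl group and the chain and whose C3 carries a 2-propanoic acid. Ring B holds a tetrasubstituted C2=C3 alkene between the quaternary C1 and the C3 methyl group, and ring A holds a trisubstituted C5=C6 alkene with the C6 methyl group. The five stereocentres fall into two clusters that cannot influence each other: the adjacent ring-fusion pair C4a/C8a (cis; 4aR,8aS), and on the heterocycle the quaternary peroxy carbon C6 (R), C3 (R) and its exocyclic neighbour, the acid α-carbon (R), with the chain at C6 cis to the side chain at C3. The O–O bond is fragile towards phosphines, low-valent metals, hydrides and strong base, the acid α-carbon is epimerisable and as a carbonyl derivative can expel the peroxide by β-elimination, and both ring alkenes can migrate under acid. The real difficulties are the cis ring fusion of defined absolute configuration next to a quaternary carbon on a carbocycle that keeps no heteroatom, the tertiary peroxide stereocentre, and the union of the halves without harm to O–O. The key step exploits ring B: C1 (gem-dimethyl), C2 (one-carbon substituent), C3 (methyl), C2=C3 and C4 as a latent carbonyl make up a 3-substituted 2,4,4-trimethylcyclohexa-2,5-dienone, whose unsubstituted enone double bond is the C4a–C8a bond. C5–C8 of ring A with the C6 methyl group are a 2-methylbutadiene, and a temporary oxygen at C5 directs the regiochemistry of the cycloaddition and later moves the alkene.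

## Logic of the disconnections

44 is taken back to 43 by changing the carboxyl C–O bonds into a primary C–OH and then to 42 (O–Si bond). The acid is unmasked last so that no enolisable β-peroxy carbonyl group meets base or an ylide. The forward oxidation must spare O–O, two alkenes and the α-centre.

42 is taken back to 41 (two C–H bonds across the linker) and 41 is cut at the bond between the two linker carbons into 23 and 39. This is the only C–C bond between the stereochemical clusters, so each half is made independently and the O–O bond enters late. The forward steps need a non-basic, non-enolisable aldehyde partner and a metal-free reduction selective for the least substituted alkene.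

23 is taken back through 22 (C–P bond) and 20 (acetal C–O bonds) to 17, by returning the C5=C6 alkene and the C7–H bond to a C5–O bond with a C6=C7 alkene. The oxygen at C5 is what the cycloaddition leaves there. The forward step must deliver hydrogen to C7 with allylic transposition, not to C5.

17 is taken back to 16 (O–Si), 15, 14 and 13 by returning the two C4–H bonds to C4=O. The carbonyl is what activates the dienophile. The forward removal must keep the C2=C3 alkene in place and must come before any basic step, because 13 is a β-silyloxy ketone with an epimerisable C4a.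

13 is cut at C4a–C5 and C8–C8a into 10 and 12. This removes ring A and three stereocentres at once and leaves two achiral, flat components. The forward step must be site-, regio-, endo- and enantioface-selective. A parity check of 13 against 44 shows cis fusion, the silyloxy group cis to C4, and the same absolute sense at C4a and C8a as in the target, so 13 needs no correction.

10 is taken back to 8 (C5–H and C6–H bonds), and 8 is cut at the bond between C3 and its one-carbon substituent into 5 and 6. 5 is cut at one C6–CH3 bond into 4 and 3, 4 at its remaining C6–CH3 bond into 2 and 3, and 2 at the enol ether C–O bond into 1. Each cut uses the 1,3-dioxygen pattern of 1 to differentiate the ring carbons. The two methyl groups are introduced one at a time, each by one enolisation and one equivalent of 3. The forward addition must reach a carbonyl flanked by a quaternary carbon, and the forward dehydrogenation must be regiospecific. The acetal on the one-carbon substituent is kept because 6 is commercial and because it can be removed at −78 °C without protic acid. The C2 methyl group of 10 leaves the catalyst only one α-C–H side to bind.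

12 is cut at the O–Si bond to 11, and the forward enolisation must favour the (1E) isomer.

39 is taken back to 38 (aldehyde C–H to C–OH), 38 is cut at the C3–O2 bond to 37, and 37 at the C6–O1 bond to 36. Both C–O bonds are made by inversion at carbon from centres of defined configuration, so C3 and C6 are set independently of each other. The forward steps need a clean backside opening at a tertiary epoxide carbon and a 6-exo displacement that beats elimination.

36 is taken back to 35 (S–O) and 34 (Si–O), 34 to 33 (imide C–N and carbonyl reduction), and 33 is cut at the C3–Cα bond into 30 and 31. The syn methyl/hydroxyl pair is the signature of an auxiliary-controlled aldol. The forward aldol must tolerate a 2,2-disubstituted epoxide.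

30 is taken back to 28 (C=O from C=C), 28 to 26 (epoxide C–O from a primary sulfonate) and 26 is cut at the C4–C5 bond into 24 and 25. The quaternary centre is bought in enantiopure form and its C–O bond is never broken before step 22.

## Other disconnections considered

Alternative 1: The cut is C4–C4a, made by an anionic oxy-Cope rearrangement. The potassium alkoxide of (1R,2S,4S)-1,3,3-trimethyl-2-(prop-1-en-2-yl)bicyclo[2.2.2]oct-5-en-2-ol A1 would rearrange to the ring B enolate, trapped with PhNTf2 as (4aR,8aS)-1,1,3,6-tetramethyl-1,4,4a,7,8,8a-hexahydronaphthalen-2-yl trifluoromethanesulfonate A2.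
- In its favour: the bicyclic framework enforces the cis fusion stereospecifically, and both alkenes arrive in their final positions, so no oxygen has to be removed from the carbocycle afterwards. On this point it is better than the chosen plan, which spends five steps (8–12) on two deoxygenations.
- Against it: the carbinol carbon of A1 lies between a methylated bridgehead and a gem-dimethyl carbon, so the isopropenyl addition that makes A1 is severely hindered and must also come from the alkene face. Absolute configuration has to be brought in earlier by an asymmetric cycloaddition to a bicyclooctenone. A2 then needs an sp2–sp3 coupling at a triflate flanked by a quaternary carbon, under palladium catalysis that a peroxide partner would not survive, so the dioxane would have to be built after the coupling.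
- Comparison: structurally it sets two stereocentres relatively (the chosen step sets three absolutely, one sacrificial). Mechanistically it is a substrate-controlled sigmatropic shift, not a catalyst-controlled cycloaddition. It is shorter after the key step but longer and less certain before it, and less convergent.

Alternative 2: The cuts are C4a–C8a and C1–C2, made by a cationic bicyclisation. Ionisation of (2E,5E)-7-hydroxy-3,7,11-trimethyldodeca-2,5,10-trien-1-yl acetate A3 would give [(4aR,8aS)-1,1,3,6-tetramethyl-1,4,4a,7,8,8a-hexahydronaphthalen-2-yl]methyl acetate A4.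
- In its favour: it builds both rings, two C–C bonds and the whole carbon skeleton in one step from a farnesyl-type chain, with the C2 one-carbon handle already at the right oxidation level. In step count it is clearly better than the chosen plan, and the handle is its equal.
- Against it: the allyl cation is achiral, so enantiocontrol would need a chiral counter-ion or confined acid. The cis/trans fusion depends on the folding of the chain. The allyl cation can be attacked at either end. The first cation can eliminate to monocyclic products before the second ring closes. The acetoxy-substituted alkene is a poor nucleophile and its acetate can participate. The final proton loss has several outlets.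
- Comparison: it forms more structure per step, but by a stepwise cationic path with many branch points, where the chosen step is concerted and catalyst-controlled. Step economy favours A4; stereochemical reliability favours the chosen plan.

Alternative 3: The cuts are the two C–O bonds of the dioxane, made together by [4+2] addition of singlet oxygen. tert-Butyl{[(2R,3E,5E)-2,6-dimethyl-7-(triethylsilyloxy)hepta-3,5-dien-1-yl]oxy}diphenylsilane A5 would give tert-butyl{(2S)-2-[(3R,6S)-6-methyl-6-(triethylsilyloxymethyl)-3,6-dihydro-1,2-dioxin-3-yl]propoxy}diphenylsilane A6.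
- In its favour: suprafacial addition to the (E,E)-diene fixes the cis relation between the C3 side chain and the C6 oxymethyl group in one neutral step. A6 would converge on 38 after diimide reduction and removal of the triethylsilyl group, so it is complementary to the chosen decalin chemistry. In step count it is the equal of steps 15–23 or slightly better.
- Against it: the trisubstituted diene terminus carries allylic hydrogens and an inside methyl group, so the ene reaction competes with the cycloaddition. The face of attack is governed only by the neighbouring methyl-bearing centre. It does not address the carbocycle at all.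
- Comparison: it makes the same ring by a pericyclic process with substrate-controlled facial selectivity, where the chosen plan uses two stereospecific inversions from centres of defined configuration. The chosen plan is the better on stereochemical certainty; A6 is equal or better on length.

Key step: step 7

Numbering: decalin atoms are numbered as in the target (C1 = gem-dimethyl carbon) in every compound; dioxane atoms are O1, O2, C3 (side-chain carbon) to C6 (quaternary carbon).

Assumption: the facial sense of the catalyst in step 7 is assigned from the α-C–H···O binding model for enones; should the adduct prove antipodal, the (S)-configured catalyst is used with no other change.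

## Route

Step 1
Reactants: 1 2-methylcyclohexane-1,3-dione
Product: 2 3-isobutoxy-2-methylcyclohex-2-en-1-one
Conditions: i-BuOH, TsOH·H2O (cat.), toluene, reflux, Dean–Stark
Reagents that add atoms: 2-methylpropan-1-ol, CC(C)CO
Why: Acid-catalysed enol etherification of the symmetrical 1,3-dione with azeotropic removal of water gives the vinylogous ester; symmetry removes any regiochemical question.

Step 2
Reactants: 2 3-isobutoxy-2-methylcyclohex-2-en-1-one; 3 iodomethane
Product: 4 3-isobutoxy-2,6-dimethylcyclohex-2-en-1-one (racemic)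
Conditions: LiN(iPr)2 (1.1 equiv), THF, −78 °C; MeI (1.2 equiv), −78 → 0 °C
Reagents that add atoms: none
Why: Stork–Danheiser kinetic α′-alkylation: the amide base removes a C6 proton of the vinylogous ester and the cross-conjugated enolate is methylated on carbon by one equivalent of iodomethane; the new centre is racemic and disappears in step 3.

Step 3
Reactants: 4 3-isobutoxy-2,6-dimethylcyclohex-2-en-1-one; 3 iodomethane
Product: 5 3-isobutoxy-2,6,6-trimethylcyclohex-2-en-1-one
Conditions: LiN(iPr)2 (1.2 equiv), THF, −78 °C; MeI (1.5 equiv), −78 °C → rt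
Reagents that add atoms: none
Why: A second kinetic α′-deprotonation at the remaining C6–H and C-methylation complete the gem-dimethyl group; afterwards no α′-hydrogen is left, so over-alkylation is excluded.

Step 4
Reactants: 5 3-isobutoxy-2,6,6-trimethylcyclohex-2-en-1-one; 6 tributyl[(methoxymethoxy)methyl]stannane
Product: 8 3-[(methoxymethoxy)methyl]-2,4,4-trimethylcyclohex-2-en-1-one, via tertiary carbinol 7 (not isolated)
Conditions: 6, n-BuLi, THF, −78 °C; add 5, −78 → −20 °C; then 1 M HCl, THF, 0 °C → rt
Reagents that add atoms: none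
Why: Tin–lithium exchange gives the α-alkoxymethyllithium, which adds 1,2 to the hindered carbonyl, which has no α′-hydrogen; dilute acid hydrolyses the enol ether and eliminates the tertiary allylic hydroxyl (Stork–Danheiser transposition), placing the new carbon next to the gem-dimethyl carbon while the acetal survives brief cold acid.

Step 5
Reactants: 8 3-[(methoxymethoxy)methyl]-2,4,4-trimethylcyclohex-2-en-1-one
Product: 10 3-[(methoxymethoxy)methyl]-2,4,4-trimethylcyclohexa-2,5-dien-1-one, via silyl dienol ether 9 (not isolated)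
Conditions: LiN(iPr)2, THF, −78 °C; Me3SiCl; then Pd(OAc)2 (1.05 equiv), MeCN, rt
Reagents that add atoms: none
Why: Saegusa–Ito dehydrogenation: kinetic deprotonation at the only α′-CH2 gives the cross-conjugated silyl dienol ether, and palladium diacetate forms an oxo-π-allyl complex of divalent palladium that loses a β-hydride to give the C5=C6 enone; the quaternary C4 excludes any other position.

Step 6
Reactants: 11 (E)-2-methylbut-2-enal
Product: 12 (E)-tert-butyldimethyl[(2-methylbuta-1,3-dien-1-yl)oxy]silane
Conditions: t-BuMe2SiOTf, Et3N, Et2O, 0 °C → rt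
Reagents that add atoms: tert-butyldimethylsilyl trifluoromethanesulfonate, CC(C)(C)[Si](C)(C)OS(=O)(=O)C(F)(F)F
Why: Soft enolisation: O-silylation of the enal and γ-deprotonation by the amine give the silyl dienol ether; the s-trans enal places oxygen anti to the new vinyl group, so the (1E) isomer should predominate, and any (1Z) isomer is unreactive in step 7.

Step 7
Reactants: 10 3-[(methoxymethoxy)methyl]-2,4,4-trimethylcyclohexa-2,5-dien-1-one; 12 (E)-tert-butyldimethyl[(2-methylbuta-1,3-dien-1-yl)oxy]silane
Product: 13 (4aS,5S,8aS)-5-[(tert-butyldimethylsilyl)oxy]-2-[(methoxymethoxy)methyl]-1,1,3,6-tetramethyl-4a,5,8,8a-tetrahydronaphthalen-4(1H)-one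
Conditions: (R)-3,3-diphenyl-1-(o-tolyl)tetrahydro-1H,3H-pyrrolo[1,2-c][1,3,2]oxazaborole (20 mol %), Tf2NH (17 mol %), CH2Cl2, −78 → −20 °C; 12 (2.5 equiv); cold pH 7 buffer
Reagents that add atoms: none
Why: The boron of the protonated oxazaborolidine binds the carbonyl lone pair syn to C6–H (the C2 methyl group closes the other side, and an α-C–H···O contact to the ring oxygen fixes the geometry), which lowers the LUMO of the C5=C6 enone only. The diene adds in a concerted, asynchronous endo [4+2] cycloaddition in which the bond from its unsubstituted CH2 terminus to the hindered β-carbon (future C8a) leads and the bond from the silyloxy-bearing terminus to the α-carbon (future C4a) follows. The closest known reaction type is the oxazaborolidinium-catalysed Diels–Alder reaction of cyclohexenones and of quinone monoketals, themselves 4,4-disubstituted cyclohexa-2,5-dienones, with silyloxydienes. Ring A is closed by intermolecular [4+2] cycloaddition, both new bonds (C4a–C5 and C8–C8a) forming suprafacially on the cis ring alkene, so the fusion can only be cis. The absolute configuration at C4a and C8a is set by the catalyst, whose aryl group covers one face of the bound enone; C5 is set relative to them by the endo orientation of the carbonyl under the diene together with the (E)-geometry of the silyl enol ether, which puts the silyloxy group cis to C4. Site selectivity comes from the substrate, because the other dienone double bond is tetrasubstituted; regioselectivity comes from the 1-silyloxy donor, whose largest HOMO coefficient lies on the remote CH2 terminus and meets the largest LUMO coefficient at the β-carbon. Work-up is cold and free of base because 13 is a β-silyloxy ketone with an epimerisable C4a.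

Step 8
Reactants: 13 (4aS,5S,8aS)-5-[(tert-butyldimethylsilyl)oxy]-2-[(methoxymethoxy)methyl]-1,1,3,6-tetramethyl-4a,5,8,8a-tetrahydronaphthalen-4(1H)-one
Product: 14 (4R,4aR,5S,8aS)-5-[(tert-butyldimethylsilyl)oxy]-2-[(methoxymethoxy)methyl]-1,1,3,6-tetramethyl-1,4,4a,5,8,8a-hexahydronaphthalen-4-ol
Conditions: NaBH4, CeCl3·7H2O, MeOH, −78 → −40 °C
Reagents that add atoms: none
Why: Luche reduction: cerium-assisted 1,2-delivery of hydride to the enone, expected from the face of H4a/H8a; it is cold and near neutral, so neither C4a epimerisation nor β-elimination of the silyloxy group intervenes, and the C4 configuration is immaterial because the centre is removed in step 10.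

Step 9
Reactants: 14 (4R,4aR,5S,8aS)-5-[(tert-butyldimethylsilyl)oxy]-2-[(methoxymethoxy)methyl]-1,1,3,6-tetramethyl-1,4,4a,5,8,8a-hexahydronaphthalen-4-ol
Product: 15 O-{(4R,4aR,5S,8aS)-5-[(tert-butyldimethylsilyl)oxy]-2-[(methoxymethoxy)methyl]-1,1,3,6-tetramethyl-1,4,4a,5,8,8a-hexahydronaphthalen-4-yl} O-phenyl carbonothioate
Conditions: PhOC(S)Cl, pyridine, DMAP (cat.), CH2Cl2, 0 °C → rt
Reagents that add atoms: O-phenyl carbonochloridothioate, S=C(Cl)Oc1ccccc1
Why: Acylation of the secondary allylic alcohol under nucleophilic catalysis gives the thionocarbonate needed for radical C–O cleavage; no alkoxide is formed, so the silyl group cannot migrate from O5 to O4.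

Step 10
Reactants: 15 O-{(4R,4aR,5S,8aS)-5-[(tert-butyldimethylsilyl)oxy]-2-[(methoxymethoxy)methyl]-1,1,3,6-tetramethyl-1,4,4a,5,8,8a-hexahydronaphthalen-4-yl} O-phenyl carbonothioate
Product: 16 (4aS,5S,8aS)-5-[(tert-butyldimethylsilyl)oxy]-2-[(methoxymethoxy)methyl]-1,1,3,6-tetramethyl-1,4,4a,5,8,8a-hexahydronaphthalene
Conditions: Bu3SnH, Et3B (cat.), air, toluene, rt
Reagents that add atoms: none
Why: Barton–McCombie deoxygenation with room-temperature initiation (no thermal [3,3] shift of the allylic thionocarbonate): the delocalised C2–C3–C4 allyl radical takes hydrogen at the less hindered secondary terminus C4 and not at C2 beside the quaternary C1, which keeps the tetrasubstituted C2=C3 alkene.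

Step 11
Reactants: 16 (4aS,5S,8aS)-5-[(tert-butyldimethylsilyl)oxy]-2-[(methoxymethoxy)methyl]-1,1,3,6-tetramethyl-1,4,4a,5,8,8a-hexahydronaphthalene
Product: 17 (4aS,5S,8aS)-2-[(methoxymethoxy)methyl]-1,1,3,6-tetramethyl-1,4,4a,5,8,8a-hexahydronaphthalen-5-ol
Conditions: Bu4NF, THF, rt
Reagents that add atoms: none
Why: Fluoride cleaves the Si–O bond of the secondary allylic silyl ether; with the C4 carbonyl gone there is no elimination or epimerisation pathway, and the acetal is inert to fluoride.

Step 12
Reactants: 17 (4aS,5S,8aS)-2-[(methoxymethoxy)methyl]-1,1,3,6-tetramethyl-1,4,4a,5,8,8a-hexahydronaphthalen-5-ol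
Product: 20 (4aR,8aS)-2-[(methoxymethoxy)methyl]-1,1,3,6-tetramethyl-1,4,4a,7,8,8a-hexahydronaphthalene, via sulfonylhydrazine adduct 18 (not isolated), via allylic diazene 19 (not isolated)
Conditions: PPh3, DEAD, 2-nitrobenzenesulfonohydrazide, THF, −30 °C; then 23 °C
Reagents that add atoms: none
Why: Mitsunobu displacement of the allylic alcohol by the sulfonylhydrazide (SN2, inversion at C5), loss of sulfinic acid on warming to the monoalkyl diazene, and suprafacial retro-ene loss of N2 deliver hydrogen to C7 and move the alkene to C5=C6; C7 becomes CH2, so no stereocentre depends on this step.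

Step 13
Reactants: 20 (4aR,8aS)-2-[(methoxymethoxy)methyl]-1,1,3,6-tetramethyl-1,4,4a,7,8,8a-hexahydronaphthalene
Product: 22 [(4aR,8aS)-1,1,3,6-tetramethyl-1,4,4a,7,8,8a-hexahydronaphthalen-2-yl]methanol, via bromomethyl ether 21 (not isolated)
Conditions: Me2BBr, CH2Cl2, −78 °C; then sat. NaHCO3, THF, 0 °C
Reagents that add atoms: none
Why: The bromoborane cleaves the acetal at −78 °C to the bromomethyl ether, which is hydrolysed on bicarbonate work-up; low temperature and the absence of protic acid keep both ring alkenes in place and avoid ionisation of the allylic C–O bond.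

Step 14
Reactants: 22 [(4aR,8aS)-1,1,3,6-tetramethyl-1,4,4a,7,8,8a-hexahydronaphthalen-2-yl]methanol
Product: 23 {[(4aR,8aS)-1,1,3,6-tetramethyl-1,4,4a,7,8,8a-hexahydronaphthalen-2-yl]methyl}triphenylphosphonium bromide
Conditions: PPh3·HBr, MeOH, rt
Reagents that add atoms: triphenylphosphine hydrobromide, [Br-].[PH+](c1ccccc1)(c1ccccc1)c1ccccc1
Why: Acid-assisted ionisation of the tetrasubstituted allylic alcohol to the allyl cation and capture by the phosphine at the primary terminus (the tertiary terminus is shielded) give the allylic phosphonium salt, as for β-cyclogeraniol-type alcohols.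

Step 15
Reactants: 24 (S)-(2-methyloxiran-2-yl)methanol; 25 allylmagnesium bromide (CH2=CHCH2MgBr)
Product: 26 (R)-2-methylhex-5-ene-1,2-diol
Conditions: CH2=CHCH2MgBr (3 equiv), CuI (10 mol %), THF, −30 → 0 °C
Reagents that add atoms: none
Why: Copper-catalysed Grignard opening of the epoxide at its CH2 carbon after deprotonation of the hydroxyl; the quaternary stereocentre is untouched, and only its descriptor changes from S to R.

Step 16
Reactants: 26 (R)-2-methylhex-5-ene-1,2-diol
Product: 28 (R)-2-(but-3-en-1-yl)-2-methyloxirane, via monotosylate 27 (not isolated)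
Conditions: NaH (2.2 equiv), THF, 0 °C; 1-tosylimidazole, 0 °C → rt
Reagents that add atoms: none
Why: One-pot sulfonylation of the primary alkoxide and 3-exo-tet closure by the tertiary alkoxide give the 2,2-disubstituted epoxide with retention at the quaternary carbon, whose C–O bond is not broken.

Step 17
Reactants: 28 (R)-2-(but-3-en-1-yl)-2-methyloxirane
Product: 30 3-[(R)-2-methyloxiran-2-yl]propanal, via ozonide 29 (not isolated)
Conditions: O3, CH2Cl2, −78 °C; then PPh3, −78 °C → rt; used as a solution
Reagents that add atoms: ozone, [O-][O+]=O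
Why: Ozonolysis of the monosubstituted alkene and reductive cleavage of the ozonide give the aldehyde; the epoxide is inert to ozone and to the phosphine in the cold.

Step 18
Reactants: 31 (R)-4-benzyl-3-propanoyl-1,3-oxazolidin-2-one; 30 3-[(R)-2-methyloxiran-2-yl]propanal
Product: 33 (R)-4-benzyl-3-{(2R,3S)-3-hydroxy-2-methyl-5-[(R)-2-methyloxiran-2-yl]pentanoyl}-1,3-oxazolidin-2-one, via boron enolate 32 (not isolated)
Conditions: 31, Bu2BOTf, i-Pr2NEt, CH2Cl2, 0 °C; 30, −78 → 0 °C; pH 7 buffer, MeOH, H2O2, 0 °C
Reagents that add atoms: none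
Why: Evans syn-aldol: the (Z)-boron enolate reacts through a closed chair transition state with the benzyl group of the (R)-auxiliary covering one enolate face, which sets the methyl-bearing centre (2R) and the carbinol (3S); the boron triflate is consumed in enolisation before the acid-sensitive epoxy aldehyde is added.

Step 19
Reactants: 33 (R)-4-benzyl-3-{(2R,3S)-3-hydroxy-2-methyl-5-[(R)-2-methyloxiran-2-yl]pentanoyl}-1,3-oxazolidin-2-one
Product: 34 (2S,3S)-2-methyl-5-[(R)-2-methyloxiran-2-yl]pentane-1,3-diol
Conditions: LiBH4, MeOH (1 equiv), THF, 0 °C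
Reagents that add atoms: none
Why: Borohydride reduces the imide carbonyl chemoselectively to the primary alcohol and releases the auxiliary; short cold exposure spares the epoxide, and no stereocentre is touched (the descriptor at C2 changes only by priority).

Step 20
Reactants: 34 (2S,3S)-2-methyl-5-[(R)-2-methyloxiran-2-yl]pentane-1,3-diol
Product: 35 (2S,3S)-1-[(tert-butyldiphenylsilyl)oxy]-2-methyl-5-[(R)-2-methyloxiran-2-yl]pentan-3-ol
Conditions: t-BuPh2SiCl, imidazole, CH2Cl2, 0 °C
Reagents that add atoms: tert-butyl(chloro)diphenylsilane, CC(C)(C)[Si](Cl)(c1ccccc1)c1ccccc1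
Why: The bulky silyl chloride takes the primary hydroxyl of the 1,3-diol selectively; the basic medium avoids acid-promoted 5-exo opening of the epoxide by the C3 hydroxyl.

Step 21
Reactants: 35 (2S,3S)-1-[(tert-butyldiphenylsilyl)oxy]-2-methyl-5-[(R)-2-methyloxiran-2-yl]pentan-3-ol
Product: 36 (2S,3S)-1-[(tert-butyldiphenylsilyl)oxy]-2-methyl-5-[(R)-2-methyloxiran-2-yl]pentan-3-yl methanesulfonate
Conditions: MsCl, Et3N, CH2Cl2, −20 → 0 °C
Reagents that add atoms: methanesulfonyl chloride, CS(=O)(=O)Cl
Why: Sulfonylation of the remaining secondary alcohol under amine base turns C3–O into a leaving group with retention, ready for inversion in step 23, and removes the hydroxyl that could open the epoxide.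

Step 22
Reactants: 36 (2S,3S)-1-[(tert-butyldiphenylsilyl)oxy]-2-methyl-5-[(R)-2-methyloxiran-2-yl]pentan-3-yl methanesulfonate
Product: 37 (2S,3S,6S)-1-[(tert-butyldiphenylsilyl)oxy]-6-hydroperoxy-7-hydroxy-2,6-dimethylheptan-3-yl methanesulfonate
Conditions: H2O2 (anhydrous, in Et2O, excess), H3PMo12O40 (cat.), Et2O, 0 °C → rt
Reagents that add atoms: hydrogen peroxide, OO
Why: Heteropolyacid-catalysed perhydrolysis of a 2,2-disubstituted epoxide: hydrogen peroxide attacks the activated tertiary carbon from the side opposite the departing oxygen (inversion), giving the tertiary hydroperoxide and the primary alcohol that becomes the aldehyde; the mesylate and silyl ether are inert.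

Step 23
Reactants: 37 (2S,3S,6S)-1-[(tert-butyldiphenylsilyl)oxy]-6-hydroperoxy-7-hydroxy-2,6-dimethylheptan-3-yl methanesulfonate
Product: 38 {(3R,6S)-3-[(S)-1-(tert-butyldiphenylsilyloxy)propan-2-yl]-6-methyl-1,2-dioxan-6-yl}methanol
Conditions: KOt-Bu (1.05 equiv), 18-crown-6, toluene, 0 °C
Reagents that add atoms: none
Why: Intramolecular alkylation of the hydroperoxide (6-exo-tet): one equivalent of base deprotonates only the far more acidic hydroperoxide, and the peroxy anion displaces the secondary mesylate with inversion, which fixes C3 as R and the cis relation between the C3 side chain and the C6 hydroxymethyl group.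

Step 24
Reactants: 38 {(3R,6S)-3-[(S)-1-(tert-butyldiphenylsilyloxy)propan-2-yl]-6-methyl-1,2-dioxan-6-yl}methanol
Product: 39 (3R,6S)-3-[(S)-1-(tert-butyldiphenylsilyloxy)propan-2-yl]-6-methyl-1,2-dioxane-6-carbaldehyde
Conditions: Dess–Martin periodinane, NaHCO3, CH2Cl2, 0 °C → rt
Reagents that add atoms: none
Why: Dess–Martin oxidation of the neopentylic primary alcohol under buffered, non-basic conditions gives the non-enolisable α-peroxy aldehyde without touching the O–O bond.

Step 25
Reactants: 23 {[(4aR,8aS)-1,1,3,6-tetramethyl-1,4,4a,7,8,8a-hexahydronaphthalen-2-yl]methyl}triphenylphosphonium bromide; 39 (3R,6S)-3-[(S)-1-(tert-butyldiphenylsilyloxy)propan-2-yl]-6-methyl-1,2-dioxane-6-carbaldehyde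
Product: 41 tert-butyl{(S)-2-[(3R,6S)-6-methyl-6-{2-[(4aR,8aS)-1,1,3,6-tetramethyl-1,4,4a,7,8,8a-hexahydronaphthalen-2-yl]ethenyl}-1,2-dioxan-3-yl]propoxy}diphenylsilane (E/Z mixture), via phosphonium ylide 40 (not isolated)
Conditions: 23, KN(SiMe3)2, THF, −78 → 0 °C; then 39, −78 °C → rt
Reagents that add atoms: none
Why: Wittig olefination: the salt-free allylic ylide adds to the non-enolisable aldehyde and the oxaphosphetane collapses to the diene; the alkene geometry is irrelevant because the bond is saturated next, and low temperature keeps the ylide away from the O–O bond.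

Step 26
Reactants: 41 tert-butyl{(S)-2-[(3R,6S)-6-methyl-6-{2-[(4aR,8aS)-1,1,3,6-tetramethyl-1,4,4a,7,8,8a-hexahydronaphthalen-2-yl]ethenyl}-1,2-dioxan-3-yl]propoxy}diphenylsilane
Product: 42 tert-butyl{(S)-2-[(3R,6R)-6-methyl-6-{2-[(4aR,8aS)-1,1,3,6-tetramethyl-1,4,4a,7,8,8a-hexahydronaphthalen-2-yl]ethyl}-1,2-dioxan-3-yl]propoxy}diphenylsilane
Conditions: KO2CN=NCO2K (excess, in portions), AcOH, MeOH–CH2Cl2, 0 °C → rt
Reagents that add atoms: none
Why: Diimide transfers H2 in a concerted syn fashion to the least substituted C=C; the tri- and tetrasubstituted ring alkenes react far more slowly, and the O–O bond is inert to this metal-free reductant.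

Step 27
Reactants: 42 tert-butyl{(S)-2-[(3R,6R)-6-methyl-6-{2-[(4aR,8aS)-1,1,3,6-tetramethyl-1,4,4a,7,8,8a-hexahydronaphthalen-2-yl]ethyl}-1,2-dioxan-3-yl]propoxy}diphenylsilane
Product: 43 (S)-2-[(3R,6R)-6-methyl-6-{2-[(4aR,8aS)-1,1,3,6-tetramethyl-1,4,4a,7,8,8a-hexahydronaphthalen-2-yl]ethyl}-1,2-dioxan-3-yl]propan-1-ol
Conditions: Bu4NF, AcOH, THF, 0 °C → rt
Reagents that add atoms: none
Why: Buffered fluoride cleaves the primary silyl ether; acetic acid keeps the medium from becoming basic enough for Kornblum–DeLaMare-type cleavage at C3–H.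

Step 28
Reactants: 43 (S)-2-[(3R,6R)-6-methyl-6-{2-[(4aR,8aS)-1,1,3,6-tetramethyl-1,4,4a,7,8,8a-hexahydronaphthalen-2-yl]ethyl}-1,2-dioxan-3-yl]propan-1-ol
Product: 44 (R)-2-[(3R,6R)-6-methyl-6-{2-[(4aR,8aS)-1,1,3,6-tetramethyl-1,4,4a,7,8,8a-hexahydronaphthalen-2-yl]ethyl}-1,2-dioxan-3-yl]propanoic acid
Conditions: TEMPO (cat.), PhI(OAc)2, MeCN–H2O, rt
Reagents that add atoms: water, O
Why: Nitroxyl-catalysed oxidation takes the primary alcohol through the aldehyde hydrate to the acid under near-neutral conditions, sparing the O–O bond, both alkenes and the α-stereocentre.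

## Compound list

1 | 2-methylcyclohexane-1,3-dione | CC1C(=O)CCCC1=O | starting material
2 | 3-isobutoxy-2-methylcyclohex-2-en-1-one | CC1=C(OCC(C)C)CCCC1=O | intermediate
3 | iodomethane | CI | starting material
4 | 3-isobutoxy-2,6-dimethylcyclohex-2-en-1-one (racemic) | CC1=C(OCC(C)C)CCC(C)C1=O | intermediate
5 | 3-isobutoxy-2,6,6-trimethylcyclohex-2-en-1-one | CC1=C(OCC(C)C)CCC(C)(C)C1=O | intermediate
6 | tributyl[(methoxymethoxy)methyl]stannane | CCCC[Sn](CCCC)(CCCC)COCOC | starting material
7 | 3-isobutoxy-1-[(methoxymethoxy)methyl]-2,6,6-trimethylcyclohex-2-en-1-ol (racemic, not isolated) | CC1=C(OCC(C)C)CCC(C)(C)C1(O)COCOC | intermediate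
8 | 3-[(methoxymethoxy)methyl]-2,4,4-trimethylcyclohex-2-en-1-one | CC1=C(COCOC)C(C)(C)CCC1=O | intermediate
9 | {[5-((methoxymethoxy)methyl)-4,4,6-trimethylcyclohexa-1,5-dien-1-yl]oxy}trimethylsilane (not isolated) | CC1=C(COCOC)C(C)(C)CC=C1O[Si](C)(C)C | intermediate
10 | 3-[(methoxymethoxy)methyl]-2,4,4-trimethylcyclohexa-2,5-dien-1-one | CC1=C(COCOC)C(C)(C)C=CC1=O | intermediate
11 | (E)-2-methylbut-2-enal | C/C=C(\C)C=O | starting material
12 | (E)-tert-butyldimethyl[(2-methylbuta-1,3-dien-1-yl)oxy]silane | C=C/C(C)=C/O[Si](C)(C)C(C)(C)C | intermediate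
13 | (4aS,5S,8aS)-5-[(tert-butyldimethylsilyl)oxy]-2-[(methoxymethoxy)methyl]-1,1,3,6-tetramethyl-4a,5,8,8a-tetrahydronaphthalen-4(1H)-one | CC1=CC[C@H]2[C@@H]([C@@H]1O[Si](C)(C)C(C)(C)C)C(=O)C(C)=C(COCOC)C2(C)C | intermediate
14 | (4R,4aR,5S,8aS)-5-[(tert-butyldimethylsilyl)oxy]-2-[(methoxymethoxy)methyl]-1,1,3,6-tetramethyl-1,4,4a,5,8,8a-hexahydronaphthalen-4-ol | CC1=CC[C@H]2[C@@H]([C@@H]1O[Si](C)(C)C(C)(C)C)[C@@H](O)C(C)=C(COCOC)C2(C)C | intermediate
15 | O-phenyl thionocarbonate of 14 at O4 | CC1=CC[C@H]2[C@@H]([C@@H]1O[Si](C)(C)C(C)(C)C)[C@@H](OC(=S)Oc3ccccc3)C(C)=C(COCOC)C2(C)C | intermediate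
16 | (4aS,5S,8aS)-5-[(tert-butyldimethylsilyl)oxy]-2-[(methoxymethoxy)methyl]-1,1,3,6-tetramethyl-1,4,4a,5,8,8a-hexahydronaphthalene | CC1=CC[C@H]2[C@@H]([C@@H]1O[Si](C)(C)C(C)(C)C)CC(C)=C(COCOC)C2(C)C | intermediate
17 | (4aS,5S,8aS)-2-[(methoxymethoxy)methyl]-1,1,3,6-tetramethyl-1,4,4a,5,8,8a-hexahydronaphthalen-5-ol | CC1=CC[C@H]2[C@@H]([C@@H]1O)CC(C)=C(COCOC)C2(C)C | intermediate
18 | N-[(4aS,5R,8aS)-2-((methoxymethoxy)methyl)-1,1,3,6-tetramethyl-1,4,4a,5,8,8a-hexahydronaphthalen-5-yl]-2-nitrobenzenesulfonohydrazide (not isolated) | CC1=CC[C@H]2[C@@H]([C@H]1N(N)S(=O)(=O)c3ccccc3[N+](=O)[O-])CC(C)=C(COCOC)C2(C)C | intermediate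
19 | [(4aS,5R,8aS)-2-((methoxymethoxy)methyl)-1,1,3,6-tetramethyl-1,4,4a,5,8,8a-hexahydronaphthalen-5-yl]diazene (not isolated) | CC1=CC[C@H]2[C@@H]([C@H]1N=N)CC(C)=C(COCOC)C2(C)C | intermediate
20 | (4aR,8aS)-2-[(methoxymethoxy)methyl]-1,1,3,6-tetramethyl-1,4,4a,7,8,8a-hexahydronaphthalene | CC1=C[C@H]2CC(C)=C(COCOC)C(C)(C)[C@H]2CC1 | intermediate
21 | (4aR,8aS)-2-[(bromomethoxy)methyl]-1,1,3,6-tetramethyl-1,4,4a,7,8,8a-hexahydronaphthalene (not isolated) | CC1=C[C@H]2CC(C)=C(COCBr)C(C)(C)[C@H]2CC1 | intermediate
22 | [(4aR,8aS)-1,1,3,6-tetramethyl-1,4,4a,7,8,8a-hexahydronaphthalen-2-yl]methanol | CC1=C[C@H]2CC(C)=C(CO)C(C)(C)[C@H]2CC1 | intermediate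
23 | {[(4aR,8aS)-1,1,3,6-tetramethyl-1,4,4a,7,8,8a-hexahydronaphthalen-2-yl]methyl}triphenylphosphonium bromide | CC1=C[C@H]2CC(C)=C(C[P+](c3ccccc3)(c3ccccc3)c3ccccc3)C(C)(C)[C@H]2CC1.[Br-] | intermediate
24 | (S)-(2-methyloxiran-2-yl)methanol | OC[C@@]1(C)CO1 | starting material
25 | allylmagnesium bromide | C=CC[Mg]Br | starting material
26 | (R)-2-methylhex-5-ene-1,2-diol | O[C@](CO)(C)CCC=C | intermediate
27 | (R)-2-hydroxy-2-methylhex-5-en-1-yl 4-methylbenzenesulfonate (not isolated) | Cc1ccc(cc1)S(=O)(=O)OC[C@](C)(O)CCC=C | intermediate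
28 | (R)-2-(but-3-en-1-yl)-2-methyloxirane | C1O[C@]1(C)CCC=C | intermediate
29 | 3-{2-[(R)-2-methyloxiran-2-yl]ethyl}-1,2,4-trioxolane (not isolated) | C1O[C@]1(C)CCC2OCOO2 | intermediate
30 | 3-[(R)-2-methyloxiran-2-yl]propanal | C1O[C@]1(C)CCC=O | intermediate
31 | (R)-4-benzyl-3-propanoyl-1,3-oxazolidin-2-one | CCC(=O)N1[C@H](Cc2ccccc2)COC1=O | starting material
32 | (Z)-dibutylboron enolate of 31 (not isolated) | CCCCB(CCCC)O/C(=C\C)N1[C@H](Cc2ccccc2)COC1=O | intermediate
33 | (R)-4-benzyl-3-{(2R,3S)-3-hydroxy-2-methyl-5-[(R)-2-methyloxiran-2-yl]pentanoyl}-1,3-oxazolidin-2-one | C1O[C@]1(C)CC[C@H](O)[C@@H](C)C(=O)N1[C@H](Cc2ccccc2)COC1=O | intermediate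
34 | (2S,3S)-2-methyl-5-[(R)-2-methyloxiran-2-yl]pentane-1,3-diol | C1O[C@]1(C)CC[C@H](O)[C@@H](C)CO | intermediate
35 | (2S,3S)-1-[(tert-butyldiphenylsilyl)oxy]-2-methyl-5-[(R)-2-methyloxiran-2-yl]pentan-3-ol | C1O[C@]1(C)CC[C@H](O)[C@@H](C)CO[Si](c1ccccc1)(c1ccccc1)C(C)(C)C | intermediate
36 | (2S,3S)-1-[(tert-butyldiphenylsilyl)oxy]-2-methyl-5-[(R)-2-methyloxiran-2-yl]pentan-3-yl methanesulfonate | C1O[C@]1(C)CC[C@H](OS(C)(=O)=O)[C@@H](C)CO[Si](c1ccccc1)(c1ccccc1)C(C)(C)C | intermediate
37 | (2S,3S,6S)-1-[(tert-butyldiphenylsilyl)oxy]-6-hydroperoxy-7-hydroxy-2,6-dimethylheptan-3-yl methanesulfonate | OC[C@](OO)(C)CC[C@H](OS(C)(=O)=O)[C@@H](C)CO[Si](c1ccccc1)(c1ccccc1)C(C)(C)C | intermediate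
38 | {(3R,6S)-3-[(S)-1-(tert-butyldiphenylsilyloxy)propan-2-yl]-6-methyl-1,2-dioxan-6-yl}methanol | OC[C@]1(C)CC[C@H]([C@@H](C)CO[Si](c2ccccc2)(c2ccccc2)C(C)(C)C)OO1 | intermediate
39 | (3R,6S)-3-[(S)-1-(tert-butyldiphenylsilyloxy)propan-2-yl]-6-methyl-1,2-dioxane-6-carbaldehyde | O=C[C@]1(C)CC[C@H]([C@@H](C)CO[Si](c2ccccc2)(c2ccccc2)C(C)(C)C)OO1 | intermediate
40 | {[(4aR,8aS)-1,1,3,6-tetramethyl-1,4,4a,7,8,8a-hexahydronaphthalen-2-yl]methylidene}triphenylphosphorane (not isolated) | CC1=C[C@H]2CC(C)=C(C=P(c3ccccc3)(c3ccccc3)c3ccccc3)C(C)(C)[C@H]2CC1 | intermediate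
41 | tert-butyl{(S)-2-[(3R,6S)-6-methyl-6-{2-[(4aR,8aS)-1,1,3,6-tetramethyl-1,4,4a,7,8,8a-hexahydronaphthalen-2-yl]ethenyl}-1,2-dioxan-3-yl]propoxy}diphenylsilane (E/Z mixture) | CC1=C[C@H]2CC(C)=C(C=C[C@]3(C)CC[C@H]([C@@H](C)CO[Si](c4ccccc4)(c4ccccc4)C(C)(C)C)OO3)C(C)(C)[C@H]2CC1 | intermediate
42 | tert-butyl{(S)-2-[(3R,6R)-6-methyl-6-{2-[(4aR,8aS)-1,1,3,6-tetramethyl-1,4,4a,7,8,8a-hexahydronaphthalen-2-yl]ethyl}-1,2-dioxan-3-yl]propoxy}diphenylsilane | CC1=C[C@H]2CC(C)=C(CC[C@]3(C)CC[C@H]([C@@H](C)CO[Si](c4ccccc4)(c4ccccc4)C(C)(C)C)OO3)C(C)(C)[C@H]2CC1 | intermediate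
43 | (S)-2-[(3R,6R)-6-methyl-6-{2-[(4aR,8aS)-1,1,3,6-tetramethyl-1,4,4a,7,8,8a-hexahydronaphthalen-2-yl]ethyl}-1,2-dioxan-3-yl]propan-1-ol | CC1=C[C@H]2CC(C)=C(CC[C@]3(C)CC[C@H]([C@@H](C)CO)OO3)C(C)(C)[C@H]2CC1 | intermediate
44 | (R)-2-[(3R,6R)-6-methyl-6-{2-[(4aR,8aS)-1,1,3,6-tetramethyl-1,4,4a,7,8,8a-hexahydronaphthalen-2-yl]ethyl}-1,2-dioxan-3-yl]propanoic acid | CC1=C[C@H]2CC(C)=C(CC[C@]3(C)CC[C@H]([C@@H](C)C(=O)O)OO3)C(C)(C)[C@H]2CC1 | target

## Step count and least certain steps

Total step count: 28 (14 to the phosphonium salt 23 including one step for the diene, 10 to the aldehyde 39, 4 after the union).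
Longest linear sequence: 17 steps (steps 1–5, 7–14 and 25–28).

Step 7 (key step). The likeliest failure is slow cycloaddition at the neopentylic β-carbon of 10, so that the temperature has to be raised to a point where catalyst control is lost. Silyl transfer from 12 could also release an achiral silyl Lewis acid that catalyses a racemic background reaction, and 13 could lose silanol by β-elimination during a long reaction. The fallback gives up catalyst control: 10 and 12 would be combined under Me2AlCl in CH2Cl2 (or simply heated) to give 13 together with its antipode ent-13 F1. Luche reduction as in step 8 would give 14 together with ent-14 F2. Esterification with (S)-2-methoxy-2-phenylacetic acid (DCC, DMAP) would give two diastereomers, the (S)-O-methylmandelate of 14 F3 and the (S)-O-methylmandelate of ent-14 F4, to be separated by chromatography or crystallisation. Methanolysis of F3 (K2CO3, MeOH) would return 14, where the route is rejoined.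

Step 10. Hydrogen transfer to the allyl radical at C2 instead of C4 would give the transposed C3=C4 alkene, and a [3,3] shift of the allylic thionocarbonate before reduction would remove the radical precursor. The fallback replaces the radical by a π-allyl complex: 14 would be converted with ClCO2Me and pyridine into the methyl carbonate of 14 F5, which with Pd(PPh3)4 (cat.) and LiBHEt3 in THF should ionise to the π-allyl complex of zerovalent palladium and accept external hydride at the less hindered terminus C4, giving 16.

Step 12. The SN2 step at C5, which lies beside the ring fusion, may be slow, leaving time for the hydrazide reagent to decompose, for SN2′ capture (which would return the C6=C7 alkene) or for elimination to a diene. The fallback avoids substitution at C5: 17 would be oxidised (Dess–Martin periodinane, NaHCO3) to the C5 enone (4aS,8aS)-2-[(methoxymethoxy)methyl]-1,1,3,6-tetramethyl-4,4a,8,8a-tetrahydronaphthalen-5(1H)-one F6 and condensed with TsNHNH2 to the tosylhydrazone of that enone F7. Reduction with catecholborane followed by NaOAc·3H2O should give the same allylic diazene by 1,2-hydride addition and loss of sulfinate, and hence 20. The enone stage must be kept cold and buffered because C4a is again epimerisable there.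

Step 22. The opening at the tertiary epoxide carbon may acquire carbocation character, which would erode the configuration at C6 or divert the epoxide into a Meinwald rearrangement; anhydrous ethereal H2O2 is also hazardous and must be handled cold behind a shield. The fallback reverses the order of the two C–O bond formations, so that the tertiary centre is attacked intramolecularly. 36 would be treated with 2-hydroperoxy-2-methoxypropane and CsOH in DMF, displacing the mesylate with inversion to give the peroxyketal tert-butyl{[(2S,3R)-3-[(2-methoxypropan-2-yl)peroxy]-2-methyl-5-((R)-2-methyloxiran-2-yl)pentyl]oxy}diphenylsilane F8. Mild aqueous acid would release the secondary hydroperoxide tert-butyl{[(2S,3R)-3-hydroperoxy-2-methyl-5-((R)-2-methyloxiran-2-yl)pentyl]oxy}diphenylsilane F9, which in the same medium should open the epoxide at C6 in 6-exo fashion with inversion and give 38. This sequence also avoids the base-mediated closure of step 23, whose own risks are E2 elimination of the mesylate and fragmentation of the β-hydroxy peroxide.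

Step 25. Both partners are neopentylic, so addition may be slow, and a betaine-like alkoxide next to the peroxy carbon could fragment with cleavage of the O–O bond, or the ylide could attack the O–O bond directly. The fallback uses a sulfone anion, which avoids phosphorus and a long-lived alkoxide. 22 would be converted by Mitsunobu reaction with 1-phenyl-1H-tetrazole-5-thiol into the sulfide 5-({[(4aR,8aS)-1,1,3,6-tetramethyl-1,4,4a,7,8,8a-hexahydronaphthalen-2-yl]methyl}sulfanyl)-1-phenyl-1H-tetrazole F10, and oxidised with (NH4)6Mo7O24 and H2O2 in EtOH to the sulfone 5-({[(4aR,8aS)-1,1,3,6-tetramethyl-1,4,4a,7,8,8a-hexahydronaphthalen-2-yl]methyl}sulfonyl)-1-phenyl-1H-tetrazole F11. Deprotonation with KN(SiMe3)2 at −78 °C and addition of 39 (Julia–Kocienski olefination) should give 41.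

## Further compounds

F1 | step 7 | (4aR,5R,8aR)-5-[(tert-butyldimethylsilyl)oxy]-2-[(methoxymethoxy)methyl]-1,1,3,6-tetramethyl-4a,5,8,8a-tetrahydronaphthalen-4(1H)-one (ent-13) | CC1=CC[C@@H]2[C@H]([C@H]1O[Si](C)(C)C(C)(C)C)C(=O)C(C)=C(COCOC)C2(C)C
F2 | step 7 | (4S,4aS,5R,8aR)-5-[(tert-butyldimethylsilyl)oxy]-2-[(methoxymethoxy)methyl]-1,1,3,6-tetramethyl-1,4,4a,5,8,8a-hexahydronaphthalen-4-ol (ent-14) | CC1=CC[C@@H]2[C@H]([C@H]1O[Si](C)(C)C(C)(C)C)[C@H](O)C(C)=C(COCOC)C2(C)C
F3 | step 7 | (S)-2-methoxy-2-phenylacetate of 14 | CC1=CC[C@H]2[C@@H]([C@@H]1O[Si](C)(C)C(C)(C)C)[C@@H](OC(=O)[C@@H](OC)c3ccccc3)C(C)=C(COCOC)C2(C)C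
F4 | step 7 | (S)-2-methoxy-2-phenylacetate of ent-14 | CC1=CC[C@@H]2[C@H]([C@H]1O[Si](C)(C)C(C)(C)C)[C@H](OC(=O)[C@@H](OC)c3ccccc3)C(C)=C(COCOC)C2(C)C
F5 | step 10 | methyl carbonate of 14 at O4 | CC1=CC[C@H]2[C@@H]([C@@H]1O[Si](C)(C)C(C)(C)C)[C@@H](OC(=O)OC)C(C)=C(COCOC)C2(C)C
F6 | step 12 | (4aS,8aS)-2-[(methoxymethoxy)methyl]-1,1,3,6-tetramethyl-4,4a,8,8a-tetrahydronaphthalen-5(1H)-one | CC1=CC[C@H]2[C@@H](C1=O)CC(C)=C(COCOC)C2(C)C
F7 | step 12 | 4-methylbenzenesulfonohydrazone of F6 | CC1=CC[C@H]2[C@@H](C1=NNS(=O)(=O)c3ccc(C)cc3)CC(C)=C(COCOC)C2(C)C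
F8 | step 22 | tert-butyl{[(2S,3R)-3-[(2-methoxypropan-2-yl)peroxy]-2-methyl-5-((R)-2-methyloxiran-2-yl)pentyl]oxy}diphenylsilane | C1O[C@]1(C)CC[C@@H](OOC(C)(C)OC)[C@@H](C)CO[Si](c1ccccc1)(c1ccccc1)C(C)(C)C
F9 | step 22 | tert-butyl{[(2S,3R)-3-hydroperoxy-2-methyl-5-((R)-2-methyloxiran-2-yl)pentyl]oxy}diphenylsilane | C1O[C@]1(C)CC[C@@H](OO)[C@@H](C)CO[Si](c1ccccc1)(c1ccccc1)C(C)(C)C
F10 | step 25 | 5-({[(4aR,8aS)-1,1,3,6-tetramethyl-1,4,4a,7,8,8a-hexahydronaphthalen-2-yl]methyl}sulfanyl)-1-phenyl-1H-tetrazole | CC1=C[C@H]2CC(C)=C(CSc3nnnn3c3ccccc3)C(C)(C)[C@H]2CC1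
F11 | step 25 | 5-({[(4aR,8aS)-1,1,3,6-tetramethyl-1,4,4a,7,8,8a-hexahydronaphthalen-2-yl]methyl}sulfonyl)-1-phenyl-1H-tetrazole | CC1=C[C@H]2CC(C)=C(CS(=O)(=O)c3nnnn3c3ccccc3)C(C)(C)[C@H]2CC1
A1 | alternative 1 | (1R,2S,4S)-1,3,3-trimethyl-2-(prop-1-en-2-yl)bicyclo[2.2.2]oct-5-en-2-ol | CC(=C)[C@]1(O)C(C)(C)[C@H]2CC[C@]1(C)C=C2
A2 | alternative 1 | (4aR,8aS)-1,1,3,6-tetramethyl-1,4,4a,7,8,8a-hexahydronaphthalen-2-yl trifluoromethanesulfonate | CC1=C[C@H]2CC(C)=C(OS(=O)(=O)C(F)(F)F)C(C)(C)[C@H]2CC1
A3 | alternative 2 | (2E,5E)-7-hydroxy-3,7,11-trimethyldodeca-2,5,10-trien-1-yl acetate (racemic at C7) | CC(=O)OC/C=C(\C)C/C=C/C(C)(O)CCC=C(C)C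
A4 | alternative 2 | [(4aR,8aS)-1,1,3,6-tetramethyl-1,4,4a,7,8,8a-hexahydronaphthalen-2-yl]methyl acetate | CC1=C[C@H]2CC(C)=C(COC(C)=O)C(C)(C)[C@H]2CC1
A5 | alternative 3 | tert-butyl{[(2R,3E,5E)-2,6-dimethyl-7-(triethylsilyloxy)hepta-3,5-dien-1-yl]oxy}diphenylsilane | CC[Si](CC)(CC)OC/C(C)=C/C=C/[C@@H](C)CO[Si](c1ccccc1)(c1ccccc1)C(C)(C)C
A6 | alternative 3 | tert-butyl{(2S)-2-[(3R,6S)-6-methyl-6-(triethylsilyloxymethyl)-3,6-dihydro-1,2-dioxin-3-yl]propoxy}diphenylsilane | CC[Si](CC)(CC)OC[C@]1(C)C=C[C@H]([C@@H](C)CO[Si](c2ccccc2)(c2ccccc2)C(C)(C)C)OO1
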